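The data were generated by integration on assumed constants, and the scatter is random.

Each unit of target takes up one starting material and one reagent, and the isomer of the product holds the same unit, so target plus isomer, which we call the pool, stays at or below the smaller charge. Here that ceiling is 100% of the starting material, which makes starting material the limiting reagent at 1.50 equivalents of reagent.

all flasks: starting material 0.40 M; initiator 24 mM; temperature 0 °C

| run | reagent | remark | time |
|---|---|---|---|
| south-east | 0.60 M | the very flask that is asked about, followed so far |  |
| flask | 0.600 M |  | 8.0 d |

- south-east (time / d: target / %): 0.417: 79.2; 1.25: 44.8; 2.50: 29.8; 4.00: 24.9; 5.00: 24.8; 6.00: 24.7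

(standard deviation of a reading: 1 percentage point)

- percentages count the starting material that a species holds: one ended chains A counts as two
- additions leave the volume as it is
- the earlier runs were read with a standard deviation of 1 percentage point
- candidate steps: initiator -> 2 initiating radical; starting material + initiating radical -> capped initiator + first chain carrier; reagent + first chain carrier <-> target + second chain carrier; starting material + second chain carrier -> released group + first chain carrier; 2 first chain carrier -> ended chains A; 2 second chain carrier -> ended chains B; target <-> isomer of the product
- the earlier runs do not show what temperature does; that part of a forecast is a guess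

- elm: at 8.0 d raise the temperature by 15 K, then wait 4.0 d
- oak: at 8.0 d add reagent, 50.0% of the amount charged, then wait 4.0 d
- alder: at 8.0 d take out 90% of the released group then present, then wait 4.0 d
- birch: change nothing and wait 4.0 d more

- target, in percent of the starting material first charged, at 8.0 d
- the option that brings most further target ("none" if no option brings more than 2 percentage points) (elm / oak / alder / birch / none)
- target present, in percent of the starting material first charged, after oak
- target present, in percent of the starting material first charged, after birch

In the south-east run, target stands highest at the first reading and then falls to a flat 24.8%. Among the candidate steps, target can go to the isomer and back, so we read the flat line as an equilibrium inside the pool.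

We bracket it. From above: the pool held at least the first reading, so the share of target at rest reads at most 31.3%. From below: a pool at the ceiling gives 24.8%, and this, target at rest divided by the pool, is the resting share.

To tighten, we take the excess over the plateau, which by the first two readings falls at 1.20 d⁻¹. Run back to the start, it reaches 115%, past the ceiling. So we commit to a full pool and the lower bound, with 0% of the starting material free and 33.3% of the reagent left.

The relaxation half-life so read, 0.578 d, is shorter than 8.0 d, so the south-east flask should be at rest. Oak and birch then leave pool and share alone, and no candidate step takes up the released group, so alder does nothing either. Elm can move the share, and a share below half suggests that the isomer lies downhill, so warming should favour target. We bet on elm, with the size a guess.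

The forecast gives 24.8% now, 24.8% after oak and 24.8% after birch, on our lower bound, but names none as best: “Heating (elm) only shifts the isomer equilibrium by an unknown, probably small, amount.”

The flask gives 23.8% now, 23.8% after oak and 23.8% after birch; the best option is elm, with a gain of 23 percentage points.

    initiator → 2 initiating radical (k = 0.00760 h⁻¹, Ea = 100 kJ mol⁻¹)
    starting material + initiating radical → capped initiator + first chain carrier (k = 74000 L mol⁻¹ s⁻¹, Ea = 18.0 kJ mol⁻¹)
    reagent + first chain carrier ⇌ target + second chain carrier (K = 2.70, k = 1.40 × 10⁷ L mol⁻¹ h⁻¹, Ea = 30.0 kJ mol⁻¹, ΔH = −15.0 kJ mol⁻¹)
    starting material + second chain carrier → released group + first chain carrier (k = 30000 L mol⁻¹ s⁻¹, Ea = 9.00 kJ mol⁻¹)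
    2 first chain carrier → ended chains A (k = 4.30 × 10⁷ L mol⁻¹ s⁻¹, Ea = 10.0 kJ mol⁻¹)
    2 second chain carrier → ended chains B (k = 1.00 × 10⁹ L mol⁻¹ s⁻¹, Ea = 8.00 kJ mol⁻¹)
    target ⇌ isomer of the product (K = 3.20, k = 0.0340 h⁻¹, Ea = 100 kJ mol⁻¹, ΔH = −45.0 kJ mol⁻¹)
    (constants at 0 °C)

Elm pays through the resting share: with the step between target and isomer taken out of the run, its gain of 23 points drops to 0 points. In the neighbour flask with 0.24 M of reagent, 0.600 equiv, reagent is limiting, with 0% of it left at the end, so the ceiling falls to 60.0%; the resting share then gives 14.9% target, and that flask holds 14.3%.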